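The earlier runs and the new flask are calculated for an exercise; the scatter is artificial.

The constants of this flask were hidden, so I took its clock from the readings of L.

- eta: J 11 mM (in portions, 2); G 22 mM; the very flask that is asked about, followed so far; portions every 12 min
- flask: J 11 mM (in portions, 2); G 22.0 mM; time 30 h; the portions of J follow each other after 12 min, the first at the start

eta run (percent of the J charged)

| time / h | L / % | J / % |
|---|---|---|
| 1.33 | 5.8 | 94.1 |
| 2.00 | 9.2 | 91.1 |
| 3.00 | 13.3 | 87.2 |
| 5.00 | 19.5 | 80.6 |
| 10.0 | 26.9 | 72.6 |
| 15.0 | 28.7 | 70.7 |

(each reading ± 0.3 percentage points)

- given per volume of solution although it is solid: G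
- steps under discussion: J + D <-> L + X; G <-> D
- at the start none of G is in solution
- the reaction counts as stopped when no species that holds the J changes by six tenths of a point or more over the second half of the time

1. which holds at 30 h: what has brought the reaction to rest, or that it has not come to rest (for what has run out or reacted, a solid counts together with what of it has only dissolved) (forward and back rates have come level / it is still moving / all of J has reacted / D has run out first)
2. the L standing at 30 h, as a percentage of the J charged

I counted turnovers. From 5.00 h to 10.0 h L rose by a = 7.4 percentage points, and over the equally long step to 15.0 h by b = 1.8 points. For a gap closing exponentially, s = b/a is the share of the gap that survives a step of length Δt. With y the last reading, that gave the turnover time τ and the plateau P: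

s = b/a = 0.243

τ = Δt / ln(a/b) = 3.54 h

P = y + b·b/(a − b) = 29.3 %

τ is the time in which the gap to the plateau falls by a factor e, the relaxation time of an approach to equilibrium, and it is a reading that carries the scatter of 0.3 points.

On the first rung, the second portion of J was in at 12 min, so on this clock I counted the flask as charged at once. On the next rung, τ, the readings of L crept towards P, and against my P the reading at 15.0 h left a gap of 0.58 points. The last rung, 30 h, held n = 8.48 turnovers, so I reckoned a rise of 0.57 points for the flask in the second half, against the mark of 0.6 points. The reading of L at 15.0 h stood for 3.16 mM of D used against 22.0 mM of G charged, with J read at 70.7 %, so I committed to level rates and L at 29.3 %.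

The forecast, from the same runs, said forward and back rates have come level and 29.3 %: “The flattening is therefore reversible equilibrium”.

The flask gave forward and back rates have come level, with L at 29.7 %, 0.40 points above my P.

    J + D ⇌ L + X (K = 1.06, k = 0.693 M⁻¹ min⁻¹)
    G ⇌ D, rate k2*(cs2 - [D]) while solid is left; crystals form when [D] > cs2 (solubility = 1.30 mM, k = 0.162 min⁻¹)

With 8.48 turnovers behind it, this flask read L 29.7 % at 30.0 h and 29.7 % at 300 h. The neighbour flask was the same flask read at 8.0 h, m = 0.848 turnovers after the reading at 5.00 h, when the gap to 29.7 % stood at 10 points:

L = 29.7 % − gap · exp(−m) = 25.4 %

The neighbour flask read L 25.1 %.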